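**Plan**
- Retrosynthesis: the chelated 5-OH is unmasked last from its methyl ether and the 8-OMe comes from an 8-phenol. Ring A is then cut at C5–C6, C7–C8 and C8–C8a into a (4-pyranon-3-yl)(methoxy)carbene chromium complex, methoxyacetylene and one CO ligand.
- The carbene goes back through the acyl chloride and the Cr(CO)5 dianion to a 6-aryl-4-pyranone-3-carboxylate. Its ring C is cut at O1–C8a, C4a–C8a and C2–C3 (flavone numbering) into tert-butyl acetoacetate, the one-carbon unit of DMF-DMA and 2,5-dimethoxybenzoyl chloride.
- Forward: ring B is bought, ring C is built first (steps 1–2), the ester becomes the carbene (steps 3–5), ring A is annulated onto the pyranone (step 7), then 8-O-methylation and 5-O-demethylation follow.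
- Enabling feature: C5 and C8 are para oxygen-bearing carbons of ring A, joined through C6–C7 on one side and through the pyranone double bond C4a=C8a on the other, which is the pattern that carbene carbon, alkyne and CO deliver onto an alkenyl carbene.
- Stereochemistry: the target has no stereocentre, so nothing has to be set or protected.

Key step: step 7

Assumption: the target is achiral, so the requirement of a single enantiomer is met as such; the push–pull enamine double bonds of 2 and 4 and the double bond of 13 carry no fixed geometry, and sodium naphthalenide is taken as a titrated stock solution in THF.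

**Step 1**
Reactants: 1 tert-butyl acetoacetate
Product: 2 tert-butyl 2-[(dimethylamino)methylidene]-3-oxobutanoate
Conditions: DMF-DMA (1.2 equiv), neat, rt → 60 °C
Reagents that add atoms: N,N-dimethylformamide dimethyl acetal, COC(OC)N(C)C
Why: Condensation of the doubly activated methylene of a β-keto ester with an amide acetal (enaminone formation) needs no added base and is routine for acetoacetates.

**Step 2**
Reactants: 2 tert-butyl 2-[(dimethylamino)methylidene]-3-oxobutanoate; 3 2,5-dimethoxybenzoyl chloride
Product: 5 tert-butyl 6-(2,5-dimethoxyphenyl)-4-oxo-4H-pyran-3-carboxylate, via acylated enaminone 4 (not isolated)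
Conditions: LiHMDS (2.2 equiv) added to 2 + 3, THF, −78 °C; then 1 M aq. HCl, Et2O, 0 °C → rt (brief)
Reagents that add atoms: none
Why: This is the enaminone-anion acylation route to 3-alkoxycarbonyl-4-pyranones: the γ-lithium enolate of 2 is C-acylated by the aroyl chloride as it forms, and on acidification the enol oxygen of the new aryl ketone displaces dimethylamine by addition–elimination to close the pyranone, while the tert-butyl ester tolerates the short cold dilute-acid treatment.

**Step 3**
Reactants: 5 tert-butyl 6-(2,5-dimethoxyphenyl)-4-oxo-4H-pyran-3-carboxylate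
Product: 6 6-(2,5-dimethoxyphenyl)-4-oxo-4H-pyran-3-carboxylic acid
Conditions: TFA/CH2Cl2 (1:3), rt
Reagents that add atoms: none
Why: Acidolysis of a tert-butyl ester through the tert-butyl cation frees the acid without the aqueous base or hot mineral acid that would open the 4-pyranone, and the aryl methyl ethers are inert to TFA.

**Step 4**
Reactants: 6 6-(2,5-dimethoxyphenyl)-4-oxo-4H-pyran-3-carboxylic acid
Product: 7 6-(2,5-dimethoxyphenyl)-4-oxo-4H-pyran-3-carbonyl chloride
Conditions: (COCl)2 (1.2 equiv), cat. DMF, CH2Cl2, 0 °C → rt; evaporate, toluene azeotrope, use crude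
Reagents that add atoms: oxalyl chloride, O=C(Cl)C(=O)Cl
Why: Vilsmeier-catalysed acid chloride formation is standard for the closely related chromone-3-carboxylic acids, and the carboxylic acid reacts far faster than the weakly nucleophilic pyranone carbonyl at this stoichiometry.

**Step 5**
Reactants: 7 6-(2,5-dimethoxyphenyl)-4-oxo-4H-pyran-3-carbonyl chloride; 8 chromium hexacarbonyl
Product: 11 pentacarbonyl[(6-(2,5-dimethoxyphenyl)-4-oxo-4H-pyran-3-yl)(methoxy)methylidene]chromium, via disodium pentacarbonylchromate 9 (not isolated), via sodium acylchromate 10 (not isolated)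
Conditions: 8, Na naphthalenide (2.0 equiv), THF, −78 °C; add 7, −78 → 0 °C; evaporate; Me3OBF4 (1.2 equiv), CH2Cl2, 0 °C
Reagents that add atoms: trimethyloxonium tetrafluoroborate, C[O+](C)C.F[B-](F)(F)F
Why: The pentacarbonylchromate dianion is acylated at the metal by acid chlorides and the resulting acylchromate is O-methylated by Meerwein's salt, the acid-chloride variant of the Fischer carbene synthesis, which avoids placing an organolithium on the base-sensitive pyranone.

**Step 6**
Reactants: 12 chloroacetaldehyde dimethyl acetal
Product: 15 methoxyacetylene, via 1-chloro-2-methoxyethene 13 (not isolated), via sodium methoxyacetylide 14 (not isolated)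
Conditions: NaNH2 (commercial, 3.1 equiv), liq. NH3, −33 °C; NH3 evaporated; cold sat. aq. NaCl, −20 °C; distil into −78 °C trap, use at once as a cold THF solution
Reagents that add atoms: none
Why: Sodium amide removes methanol and then hydrogen chloride from the chloroacetal (double β-elimination) and holds the ynol ether as its acetylide until protonation, the standard preparative route to alkoxyacetylenes.

**Step 7**
Reactants: 11 pentacarbonyl[(6-(2,5-dimethoxyphenyl)-4-oxo-4H-pyran-3-yl)(methoxy)methylidene]chromium; 15 methoxyacetylene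
Product: 17 2-(2,5-dimethoxyphenyl)-8-hydroxy-5,7-dimethoxy-4H-chromen-4-one, via tricarbonylchromium arene complex 16 (not isolated)
Conditions: 15 (3 equiv), THF, 50 °C, sealed tube, Ar; then air, MeCN, rt; filtration through silica
Reagents that add atoms: none
Why: Proposed new method: thermal loss of one CO from 11 (assisted by the neighbouring C4 carbonyl, which can occupy the vacant site) lets methoxyacetylene bind and insert into the Cr=C bond with its CH carbon on the carbene carbon (C5–C6); CO then inserts at the methoxy-bearing carbon to give a chromium-bound dienylketene (C7–C8), which closes onto the pyranone C2–H carbon (C8–C8a) and tautomerises to the phenol, held as the Cr(CO)3 complex 16 until air releases 17. The closest known reaction type is the Dötz benzannulation of alkenyl- and heteroaryl(alkoxy)carbene chromium complexes with alkynes, including closures onto an oxygen-bearing ring carbon of 3-furyl complexes, but a 4-pyranon-3-yl carbene combined with a terminal ynol ether has no counterpart. Ring A, a six-membered carbocycle, is closed by 6π-electrocyclisation of the metal-bound dienylketene (formal [3+2+1]), and no stereocentre is formed. The step needs regioselective alkyne insertion (5,7,8- against 5,6,8-oxygenation), which is secured because the unsubstituted, more nucleophilic alkyne terminus bonds to the electrophilic carbene carbon while the larger methoxy-bearing carbon lies next to the CO-derived carbon, so sterics and polarity point the same way. It also needs CO insertion to beat cyclopentannulation and double alkyne uptake, which chromium, an alkoxycarbene, an ether solvent and moderate temperature favour, and the ketene can reach only C2–H because the other neighbour of the carbene-bearing carbon is the C4 carbonyl.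

**Step 8**
Reactants: 17 2-(2,5-dimethoxyphenyl)-8-hydroxy-5,7-dimethoxy-4H-chromen-4-one
Product: 18 2-(2,5-dimethoxyphenyl)-5,7,8-trimethoxy-4H-chromen-4-one
Conditions: MeI (1.5 equiv), K2CO3, DMF, rt
Reagents that add atoms: iodomethane, CI
Why: Williamson methylation of the only free phenol proceeds through its phenoxide, and no other acidic or alkylatable site is present.

**Step 9**
Reactants: 18 2-(2,5-dimethoxyphenyl)-5,7,8-trimethoxy-4H-chromen-4-one
Product: 20 5-hydroxy-7,8,2',5'-tetramethoxyflavone [2-(2,5-dimethoxyphenyl)-5-hydroxy-7,8-dimethoxy-4H-chromen-4-one], via dichloroboryl chelate 19 (not isolated)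
Conditions: BCl3 (1 M in CH2Cl2, 2.5 equiv), CH2Cl2, −78 → 0 °C; then H2O, rt
Reagents that add atoms: none
Why: Boron trichloride binds the C4 carbonyl and the peri 5-methoxy oxygen in a six-membered chelate and chloride removes only that methyl group, the standard chelation-directed 5-O-demethylation of polymethoxyflavones, while the 7-, 8-, 2'- and 5'-ethers have no carbonyl neighbour and stay intact at low temperature.

**Compound list**
1 | tert-butyl acetoacetate | CC(=O)CC(=O)OC(C)(C)C | starting material
2 | tert-butyl 2-[(dimethylamino)methylidene]-3-oxobutanoate (geometry not fixed) | CC(=O)C(=CN(C)C)C(=O)OC(C)(C)C | intermediate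
3 | 2,5-dimethoxybenzoyl chloride | COc1ccc(OC)c(C(=O)Cl)c1 | starting material
4 | tert-butyl 5-(2,5-dimethoxyphenyl)-2-[(dimethylamino)methylidene]-3,5-dioxopentanoate (formed as its lithium enolate, written as the neutral diketone; not isolated) | CN(C)C=C(C(=O)OC(C)(C)C)C(=O)CC(=O)c1cc(OC)ccc1OC | intermediate
5 | tert-butyl 6-(2,5-dimethoxyphenyl)-4-oxo-4H-pyran-3-carboxylate | CC(C)(C)OC(=O)c1coc(-c2cc(OC)ccc2OC)cc1=O | intermediate
6 | 6-(2,5-dimethoxyphenyl)-4-oxo-4H-pyran-3-carboxylic acid | OC(=O)c1coc(-c2cc(OC)ccc2OC)cc1=O | intermediate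
7 | 6-(2,5-dimethoxyphenyl)-4-oxo-4H-pyran-3-carbonyl chloride | O=C(Cl)c1coc(-c2cc(OC)ccc2OC)cc1=O | intermediate
8 | chromium hexacarbonyl | O=C=[Cr](=C=O)(=C=O)(=C=O)(=C=O)=C=O | starting material
9 | disodium pentacarbonylchromate (not isolated) | [Na+].[Na+].O=C=[Cr-2](=C=O)(=C=O)(=C=O)=C=O | intermediate
10 | sodium pentacarbonyl[6-(2,5-dimethoxyphenyl)-4-oxo-4H-pyran-3-carbonyl]chromate (not isolated) | [Na+].[O-]C(=[Cr](=C=O)(=C=O)(=C=O)(=C=O)=C=O)c1coc(-c2cc(OC)ccc2OC)cc1=O | intermediate
11 | pentacarbonyl[(6-(2,5-dimethoxyphenyl)-4-oxo-4H-pyran-3-yl)(methoxy)methylidene]chromium | COC(=[Cr](=C=O)(=C=O)(=C=O)(=C=O)=C=O)c1coc(-c2cc(OC)ccc2OC)cc1=O | intermediate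
12 | chloroacetaldehyde dimethyl acetal | COC(CCl)OC | starting material
13 | 1-chloro-2-methoxyethene (E/Z mixture, not isolated) | COC=CCl | intermediate
14 | sodium methoxyacetylide (not isolated) | [Na+].[C-]#COC | intermediate
15 | methoxyacetylene | C#COC | intermediate
16 | tricarbonyl[η6-2-(2,5-dimethoxyphenyl)-8-hydroxy-5,7-dimethoxy-4H-chromen-4-one]chromium, Cr(CO)3 on ring A, written as arene plus Cr(CO)3 fragment (not isolated) | COc1ccc(OC)c(-c2cc(=O)c3c(OC)cc(OC)c(O)c3o2)c1.O=C=[Cr](=C=O)=C=O | intermediate
17 | 2-(2,5-dimethoxyphenyl)-8-hydroxy-5,7-dimethoxy-4H-chromen-4-one | COc1ccc(OC)c(-c2cc(=O)c3c(OC)cc(OC)c(O)c3o2)c1 | intermediate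
18 | 2-(2,5-dimethoxyphenyl)-5,7,8-trimethoxy-4H-chromen-4-one | COc1ccc(OC)c(-c2cc(=O)c3c(OC)cc(OC)c(OC)c3o2)c1 | intermediate
19 | 5-(dichloroboryloxy)-2-(2,5-dimethoxyphenyl)-7,8-dimethoxy-4H-chromen-4-one, boron chelated to the C4 carbonyl (not isolated) | COc1ccc(OC)c(-c2cc(=O)c3c(OB(Cl)Cl)cc(OC)c(OC)c3o2)c1 | intermediate
20 | 5-hydroxy-7,8,2',5'-tetramethoxyflavone | COc1ccc(OC)c(-c2cc(=O)c3c(O)cc(OC)c(OC)c3o2)c1 | target

**Count**
Total steps: 9. Longest linear sequence: 8 steps (steps 1–5 and 7–9 from tert-butyl acetoacetate); step 6 is a one-step side branch.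

**Steps most likely to fail**

1. Step 7 (proposed new method). After alkyne insertion the donor-stabilised vinylcarbene may fail to take up CO, the ynol ether may polymerise on warming, cyclopentannulation or double alkyne uptake may compete, and the electron-rich phenol may be over-oxidised to the quinone during air demetallation. The fallback is a Baker–Venkataraman flavone synthesis that sets out from 3 and comes back at 18. Acid chloride 3 would acylate purchased 1-(2-hydroxy-3,4,6-trimethoxyphenyl)ethanone (pyridine, DMAP, CH2Cl2) to give 2-acetyl-3,5,6-trimethoxyphenyl 2,5-dimethoxybenzoate F1. Base-induced acyl migration (KOH, pyridine, 50 °C) would give 1-(2,5-dimethoxyphenyl)-3-(2-hydroxy-3,4,6-trimethoxyphenyl)propane-1,3-dione F2. Cyclodehydration (H2SO4, AcOH, 90 °C) would then give 18, which continues with step 9.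

2. Step 5. The strongly reducing chromate dianion may transfer an electron to, or add conjugately to, the pyranone ring, or reduce the acid chloride instead of being acylated at chromium. The fallback is the organometallic Fischer route; it sets out from 6 and comes back at 11. Iododecarboxylation of 6 (NIS, cat. LiOAc, MeCN/H2O, a Hunsdiecker-type halodecarboxylation at the enol-ether β-carbon) would give 2-(2,5-dimethoxyphenyl)-5-iodo-4H-pyran-4-one F3. Iodine–magnesium exchange (iPrMgCl·LiCl, THF, −40 °C) would give chloro[6-(2,5-dimethoxyphenyl)-4-oxo-4H-pyran-3-yl]magnesium F4. Addition of F4 to chromium hexacarbonyl 8 would give chloromagnesium pentacarbonyl[6-(2,5-dimethoxyphenyl)-4-oxo-4H-pyran-3-carbonyl]chromate F5, and O-methylation with Me3OBF4 would give 11.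

3. Step 9. The Lewis acid may also cleave the 7-, 8- or 2'-ethers, or stop short of full 5-O-demethylation. The fallback replaces ether cleavage by a redox route; it sets out from 17 and comes back at 20, bypassing steps 8 and 9. Oxidative demethylation of the para-methoxyphenol (PhI(OAc)2, MeCN/H2O, 0 °C, which leaves the dimethoxyphenyl ring alone) would give 2-(2,5-dimethoxyphenyl)-7-methoxy-4H-chromene-4,5,8-trione F6. Reduction (Na2S2O4, EtOAc/H2O) would give 2-(2,5-dimethoxyphenyl)-5,8-dihydroxy-7-methoxy-4H-chromen-4-one F7. Methylation with MeI (1.05 equiv) and K2CO3 in acetone under nitrogen would then alkylate only the 8-OH, since the 5-OH is hydrogen-bonded to the C4 carbonyl, and would give 20.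

**Further compounds**
F1 | step 7 | 2-acetyl-3,5,6-trimethoxyphenyl 2,5-dimethoxybenzoate | CC(=O)c1c(OC)cc(OC)c(OC)c1OC(=O)c1cc(OC)ccc1OC
F2 | step 7 | 1-(2,5-dimethoxyphenyl)-3-(2-hydroxy-3,4,6-trimethoxyphenyl)propane-1,3-dione | COc1ccc(OC)c(C(=O)CC(=O)c2c(OC)cc(OC)c(OC)c2O)c1
F3 | step 5 | 2-(2,5-dimethoxyphenyl)-5-iodo-4H-pyran-4-one | COc1ccc(OC)c(-c2cc(=O)c(I)co2)c1
F4 | step 5 | chloro[6-(2,5-dimethoxyphenyl)-4-oxo-4H-pyran-3-yl]magnesium | COc1ccc(OC)c(-c2cc(=O)c([Mg]Cl)co2)c1
F5 | step 5 | chloromagnesium pentacarbonyl[6-(2,5-dimethoxyphenyl)-4-oxo-4H-pyran-3-carbonyl]chromate | Cl[Mg+].[O-]C(=[Cr](=C=O)(=C=O)(=C=O)(=C=O)=C=O)c1coc(-c2cc(OC)ccc2OC)cc1=O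
F6 | step 9 | 2-(2,5-dimethoxyphenyl)-7-methoxy-4H-chromene-4,5,8-trione | COc1ccc(OC)c(C2=CC(=O)C3=C(O2)C(=O)C(OC)=CC3=O)c1
F7 | step 9 | 2-(2,5-dimethoxyphenyl)-5,8-dihydroxy-7-methoxy-4H-chromen-4-one | COc1ccc(OC)c(-c2cc(=O)c3c(O)cc(OC)c(O)c3o2)c1
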